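**Retrosynthetic overview**

1. The trans‑decalin, the C10 formyl group and the C8 exocyclic methylene are made in one final step: a gold‑triggered 6‑exo‑dig enyne cyclisation closes ring B and is ended by a ring‑contracting 1,2‑shift (seven‑ to six‑membered) that turns a 2‑alkylidene‑cycloheptanol into ring A with its angular CHO.
2. The Z‑alkylidene and the complete butenolide side chain come from a boron‑tethered ring‑closing metathesis / B‑alkyl Suzuki coupling on a 2‑methylidene‑cycloheptanol with but‑3‑enylboronic acid and 3‑bromofuran‑2(5H)‑one.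
3. The seven‑membered carbocycle comes from a regioselective one‑carbon diazo ring expansion of a cyclohexanone.
4. C4 (quaternary) and C5 are set by a catalytic asymmetric Diels–Alder reaction of methacrolein with a 2‑silyloxy diene built from pent‑4‑ynal and acetone.
5. Ring order: carbocycle (six, then seven; the future ring A) → ring B and ring A together in the last step; the butenolide ring is carried in intact.

Carbon labels C1–C20 below follow labdane numbering of the target (C4 bears CH3/CH2OAc, C10 the CHO, C8 the methylene, C9 the side chain).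

Assumption: pent‑4‑ynal, but‑3‑enylboronic acid and 3‑bromofuran‑2(5H)‑one are taken as purchasable, and the (R)‑oxazaborolidine is assumed to give the (1R,2S) Diels–Alder adduct (otherwise its antipode is used).

**Step 1**
Reactants: 1 pent‑4‑ynal; 2 acetone
Product: 3 (3E)‑oct‑3‑en‑7‑yn‑2‑one
Conditions: acetone (solvent), morpholinium trifluoroacetate (20 mol%), 70 °C
Reagents that add atoms: none
Why: Amine‑catalysed aldol condensation of an unbranched aldehyde with excess acetone gives the thermodynamic E‑enone.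

**Step 2**
Reactants: 3 (3E)‑oct‑3‑en‑7‑yn‑2‑one
Product: 4 triethyl{[(3E)‑8‑(triethylsilyl)octa‑1,3‑dien‑7‑yn‑2‑yl]oxy}silane
Conditions: LiN(iPr)2 (2.2 equiv), THF, −78 °C; Et3SiCl (2.3 equiv), −78 °C to 0 °C
Reagents that add atoms: chlorotriethylsilane, CC[Si](Cl)(CC)CC
Why: Kinetic (cross‑conjugated) enolate formation and acetylide formation followed by double silylation give the 2‑silyloxy diene and at the same time mask the alkyne for the later metathesis.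

**Step 3**
Reactants: 4 triethyl{[(3E)‑8‑(triethylsilyl)octa‑1,3‑dien‑7‑yn‑2‑yl]oxy}silane; 5 methacrolein
Product: 6 (1R,2S)‑1‑methyl‑4‑[(triethylsilyl)oxy]‑2‑[4‑(triethylsilyl)but‑3‑yn‑1‑yl]cyclohex‑3‑ene‑1‑carbaldehyde
Conditions: (R)‑o‑tolyl‑CBS‑oxazaborolidine·AlBr3 (5 mol%), CH2Cl2, −78 °C
Reagents that add atoms: none
Why: Chiral Lewis acid catalysed Diels–Alder reaction in which the 2‑silyloxy group and the alkyl substituent both direct the substituted diene terminus to the α‑carbon of the enal, the endo (formyl) transition state places CHO cis to the butynyl chain, and the catalyst face selection sets C4 (quaternary) and C5.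

**Step 4**
Reactants: 6 (1R,2S)‑1‑methyl‑4‑[(triethylsilyl)oxy]‑2‑[4‑(triethylsilyl)but‑3‑yn‑1‑yl]cyclohex‑3‑ene‑1‑carbaldehyde
Product: 8 {(1R,2S)‑1‑methyl‑4‑[(triethylsilyl)oxy]‑2‑[4‑(triethylsilyl)but‑3‑yn‑1‑yl]cyclohex‑3‑en‑1‑yl}methyl acetate, via primary alcohol 7 (not isolated)
Conditions: NaBH4, EtOH–THF, −20 °C; then Ac2O, pyridine, DMAP (cat.), 0 °C to rt
Reagents that add atoms: acetic anhydride, CC(=O)OC(C)=O
Why: Chemoselective hydride reduction of the aldehyde (the silyl enol ether is inert) and acetylation install the C19 acetate before any C20 aldehyde exists, so no lactol can form later.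

**Step 5**
Reactants: 8 {(1R,2S)‑1‑methyl‑4‑[(triethylsilyl)oxy]‑2‑[4‑(triethylsilyl)but‑3‑yn‑1‑yl]cyclohex‑3‑en‑1‑yl}methyl acetate
Product: 9 {(1R,2S,3S)‑1‑methyl‑4‑oxo‑3‑[(phenylsulfanyl)methyl]‑2‑[4‑(triethylsilyl)but‑3‑yn‑1‑yl]cyclohexyl}methyl acetate
Conditions: PhSCH2Cl, ZnBr2 (10 mol%), CH2Cl2, 0 °C to rt
Reagents that add atoms: chloromethyl phenyl sulfide, ClCSc1ccccc1
Why: Lewis acid mediated alkylation of the regiodefined silyl enol ether with an α‑chloro sulfide puts a masked methylene on C10 only, trans to the C5 chain.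

**Step 6**
Reactants: 9 {(1R,2S,3S)‑1‑methyl‑4‑oxo‑3‑[(phenylsulfanyl)methyl]‑2‑[4‑(triethylsilyl)but‑3‑yn‑1‑yl]cyclohexyl}methyl acetate
Product: 11 {(1R,2S,3S)‑1‑methyl‑4‑oxo‑3‑[(phenylsulfanyl)methyl]‑2‑[4‑(triethylsilyl)but‑3‑yn‑1‑yl]cycloheptyl}methyl acetate, via α‑silyl ketone 10 (not isolated)
Conditions: Me3SiCHN2 (1.3 equiv), Sc(OTf)3 (10 mol%), CH2Cl2, −40 °C to 0 °C; then 1 M HCl, THF
Reagents that add atoms: trimethylsilyldiazomethane, C[Si](C)(C)C=[N+]=[N-]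
Why: Lewis acid catalysed diazoalkane homologation (Tiffeneau–Demjanov type 1,2‑shift) in which the unsubstituted α‑CH2 migrates in preference to the substituted C10, inserting the future C1 next to the carbonyl C20.

**Step 7**
Reactants: 11 {(1R,2S,3S)‑1‑methyl‑4‑oxo‑3‑[(phenylsulfanyl)methyl]‑2‑[4‑(triethylsilyl)but‑3‑yn‑1‑yl]cycloheptyl}methyl acetate
Product: 12 {(1R,2S,3S)‑4‑hydroxy‑1‑methyl‑3‑[(phenylsulfanyl)methyl]‑2‑[4‑(triethylsilyl)but‑3‑yn‑1‑yl]cycloheptyl}methyl acetate (both carbinol epimers)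
Conditions: NaBH4, MeOH, 0 °C
Reagents that add atoms: none
Why: Simple ketone reduction; the configuration of the new carbinol (C20) is irrelevant because this carbon becomes the aldehyde.

**Step 8**
Reactants: 12 {(1R,2S,3S)‑4‑hydroxy‑1‑methyl‑3‑[(phenylsulfanyl)methyl]‑2‑[4‑(triethylsilyl)but‑3‑yn‑1‑yl]cycloheptyl}methyl acetate
Product: 14 {(1R,2R)‑4‑hydroxy‑1‑methyl‑3‑methylidene‑2‑[4‑(triethylsilyl)but‑3‑yn‑1‑yl]cycloheptyl}methyl acetate, via sulfoxide 13 (not isolated)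
Conditions: mCPBA (1.0 equiv), CH2Cl2, −78 °C; then toluene, CaCO3, 110 °C
Reagents that add atoms: none
Why: Sulfide oxidation and thermal sulfoxide syn‑elimination, whose only β‑hydrogen is on C10, give the exocyclic methylene allylic alcohol.

**Step 9**
Reactants: 14 {(1R,2R)‑4‑hydroxy‑1‑methyl‑3‑methylidene‑2‑[4‑(triethylsilyl)but‑3‑yn‑1‑yl]cycloheptyl}methyl acetate; 15 but‑3‑en‑1‑ylboronic acid; 16 3‑bromofuran‑2(5H)‑one
Product: 19 {(1R,2R,3Z)‑4‑hydroxy‑1‑methyl‑3‑[3‑(2‑oxo‑2,5‑dihydrofuran‑3‑yl)propylidene]‑2‑[4‑(triethylsilyl)but‑3‑yn‑1‑yl]cycloheptyl}methyl acetate, via open boronic ester 17 (not isolated), via cyclic boronate 18 (not isolated)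
Conditions: 15 (1.1 equiv), 4 Å MS, toluene, rt; second‑generation Grubbs catalyst (10 mol%), 80 °C; then 16, Pd(OAc)2 (5 mol%), RuPhos (10 mol%), K3PO4, toluene–H2O, 70 °C
Reagents that add atoms: none
Why: Transient boron‑tethered ring‑closing metathesis forms the trisubstituted alkene inside a seven‑membered oxaborepine, which can only be Z (C11 cis to the carbinol carbon), and B‑alkyl Suzuki–Miyaura coupling of that boronate with the bromobutenolide then completes the side chain and frees the alcohol.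

**Step 10**
Reactants: 19 {(1R,2R,3Z)‑4‑hydroxy‑1‑methyl‑3‑[3‑(2‑oxo‑2,5‑dihydrofuran‑3‑yl)propylidene]‑2‑[4‑(triethylsilyl)but‑3‑yn‑1‑yl]cycloheptyl}methyl acetate
Product: 20 {(1R,2R,3Z)‑2‑(but‑3‑yn‑1‑yl)‑4‑hydroxy‑1‑methyl‑3‑[3‑(2‑oxo‑2,5‑dihydrofuran‑3‑yl)propylidene]cycloheptyl}methyl acetate
Conditions: AgF (1.5 equiv), MeOH–CH2Cl2, rt, dark; then 1 M HCl
Reagents that add atoms: none
Why: Silver‑mediated protodesilylation of the alkynylsilane is neutral enough to leave the acetate, the butenolide and the allylic alcohol untouched.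

**Step 11**
Reactants: 20 {(1R,2R,3Z)‑2‑(but‑3‑yn‑1‑yl)‑4‑hydroxy‑1‑methyl‑3‑[3‑(2‑oxo‑2,5‑dihydrofuran‑3‑yl)propylidene]cycloheptyl}methyl acetate
Product: 21 [(1R,4aR,5R,8aR)‑4a‑formyl‑1‑methyl‑6‑methylidene‑5‑[2‑(2‑oxo‑2,5‑dihydrofuran‑3‑yl)ethyl]decahydronaphthalen‑1‑yl]methyl acetate
Conditions: (JohnPhos)Au(NCMe)SbF6 (5 mol%), CH2Cl2, 0 °C to rt
Reagents that add atoms: none
Why: Proposed new method: cationic monovalent gold activates the terminal alkyne, the Z‑alkene attacks through C9 in a chair‑like 6‑exo‑dig mode from the face of the C5 tether, and the tertiary C10 cation is quenched anti by a semipinacol 1,2‑shift of ring carbon C1 from the carbinol carbon (seven‑ to six‑membered ring contraction giving the C20 aldehyde) before protodeauration leaves the C8 methylene, so anti addition across the Z‑alkene sets C9 and C10 and forces the trans ring fusion; the closest known reactions are gold‑catalysed cyclisation/pinacol shifts of 3‑silyloxy‑1,5‑enynes and alkoxycyclisations of 1,6‑enynes.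

**Compound list**

1 | pent‑4‑ynal | C#CCCC=O | starting material
2 | acetone | CC(C)=O | starting material
3 | (3E)‑oct‑3‑en‑7‑yn‑2‑one | CC(=O)/C=C/CCC#C | intermediate
4 | triethyl{[(3E)‑8‑(triethylsilyl)octa‑1,3‑dien‑7‑yn‑2‑yl]oxy}silane | C=C(O[Si](CC)(CC)CC)/C=C/CCC#C[Si](CC)(CC)CC | intermediate
5 | methacrolein (2‑methylprop‑2‑enal) | CC(=C)C=O | starting material
6 | (1R,2S)‑1‑methyl‑4‑[(triethylsilyl)oxy]‑2‑[4‑(triethylsilyl)but‑3‑yn‑1‑yl]cyclohex‑3‑ene‑1‑carbaldehyde (CHO cis to the butynyl chain) | O=C[C@]1(C)CCC(O[Si](CC)(CC)CC)=C[C@@H]1CCC#C[Si](CC)(CC)CC | intermediate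
7 | {(1R,2S)‑1‑methyl‑4‑[(triethylsilyl)oxy]‑2‑[4‑(triethylsilyl)but‑3‑yn‑1‑yl]cyclohex‑3‑en‑1‑yl}methanol | OC[C@]1(C)CCC(O[Si](CC)(CC)CC)=C[C@@H]1CCC#C[Si](CC)(CC)CC | intermediate (not isolated)
8 | {(1R,2S)‑1‑methyl‑4‑[(triethylsilyl)oxy]‑2‑[4‑(triethylsilyl)but‑3‑yn‑1‑yl]cyclohex‑3‑en‑1‑yl}methyl acetate | CC(=O)OC[C@]1(C)CCC(O[Si](CC)(CC)CC)=C[C@@H]1CCC#C[Si](CC)(CC)CC | intermediate
9 | {(1R,2S,3S)‑1‑methyl‑4‑oxo‑3‑[(phenylsulfanyl)methyl]‑2‑[4‑(triethylsilyl)but‑3‑yn‑1‑yl]cyclohexyl}methyl acetate | CC(=O)OC[C@]1(C)CCC(=O)[C@@H](CSc2ccccc2)[C@@H]1CCC#C[Si](CC)(CC)CC | intermediate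
10 | {(1R,2S,3S)‑1‑methyl‑4‑oxo‑3‑[(phenylsulfanyl)methyl]‑2‑[4‑(triethylsilyl)but‑3‑yn‑1‑yl]‑5‑(trimethylsilyl)cycloheptyl}methyl acetate | CC(=O)OC[C@]1(C)CCC([Si](C)(C)C)C(=O)[C@@H](CSc2ccccc2)[C@@H]1CCC#C[Si](CC)(CC)CC | intermediate (not isolated)
11 | {(1R,2S,3S)‑1‑methyl‑4‑oxo‑3‑[(phenylsulfanyl)methyl]‑2‑[4‑(triethylsilyl)but‑3‑yn‑1‑yl]cycloheptyl}methyl acetate | CC(=O)OC[C@]1(C)CCCC(=O)[C@@H](CSc2ccccc2)[C@@H]1CCC#C[Si](CC)(CC)CC | intermediate
12 | {(1R,2S,3S)‑4‑hydroxy‑1‑methyl‑3‑[(phenylsulfanyl)methyl]‑2‑[4‑(triethylsilyl)but‑3‑yn‑1‑yl]cycloheptyl}methyl acetate (both C4 carbinol epimers) | CC(=O)OC[C@]1(C)CCCC(O)[C@@H](CSc2ccccc2)[C@@H]1CCC#C[Si](CC)(CC)CC | intermediate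
13 | {(1R,2S,3S)‑4‑hydroxy‑1‑methyl‑3‑[(phenylsulfinyl)methyl]‑2‑[4‑(triethylsilyl)but‑3‑yn‑1‑yl]cycloheptyl}methyl acetate | CC(=O)OC[C@]1(C)CCCC(O)[C@@H](CS(=O)c2ccccc2)[C@@H]1CCC#C[Si](CC)(CC)CC | intermediate (not isolated)
14 | {(1R,2R)‑4‑hydroxy‑1‑methyl‑3‑methylidene‑2‑[4‑(triethylsilyl)but‑3‑yn‑1‑yl]cycloheptyl}methyl acetate (both carbinol epimers) | CC(=O)OC[C@]1(C)CCCC(O)C(=C)[C@@H]1CCC#C[Si](CC)(CC)CC | intermediate
15 | but‑3‑en‑1‑ylboronic acid | C=CCCB(O)O | starting material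
16 | 3‑bromofuran‑2(5H)‑one | BrC1=CCOC1=O | starting material
17 | mono‑ester of but‑3‑en‑1‑ylboronic acid with the ring carbinol of 14 | C=CCCB(O)OC1CCC[C@@](C)(COC(C)=O)[C@@H](CCC#C[Si](CC)(CC)CC)C1=C | intermediate (not isolated)
18 | cyclic boronate: 2‑hydroxy‑1,2‑oxaborepine ring (O on the carbinol carbon, B on C12) fused to the cycloheptane, ring alkene Z | OB1CC/C=C2\C(O1)CCC[C@@](C)(COC(C)=O)[C@H]2CCC#C[Si](CC)(CC)CC | intermediate (not isolated)
19 | {(1R,2R,3Z)‑4‑hydroxy‑1‑methyl‑3‑[3‑(2‑oxo‑2,5‑dihydrofuran‑3‑yl)propylidene]‑2‑[4‑(triethylsilyl)but‑3‑yn‑1‑yl]cycloheptyl}methyl acetate | OC1CCC[C@@](C)(COC(C)=O)[C@@H](CCC#C[Si](CC)(CC)CC)/C1=C/CCC1=CCOC1=O | intermediate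
20 | {(1R,2R,3Z)‑2‑(but‑3‑yn‑1‑yl)‑4‑hydroxy‑1‑methyl‑3‑[3‑(2‑oxo‑2,5‑dihydrofuran‑3‑yl)propylidene]cycloheptyl}methyl acetate | OC1CCC[C@@](C)(COC(C)=O)[C@@H](CCC#C)/C1=C/CCC1=CCOC1=O | intermediate
21 | [(1R,4aR,5R,8aR)‑4a‑formyl‑1‑methyl‑6‑methylidene‑5‑[2‑(2‑oxo‑2,5‑dihydrofuran‑3‑yl)ethyl]decahydronaphthalen‑1‑yl]methyl acetate | C=C1CC[C@@H]2[C@](C)(COC(C)=O)CCC[C@@]2(C=O)[C@@H]1CCC1=CCOC1=O | target

**Step count and risks**

Total steps: 11. Longest linear sequence: 11 (from pent‑4‑ynal; all other inputs are purchased).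

Steps most likely to fail:

Step 11 (the proposed gold cascade; risks are a hydride shift instead of the ring‑carbon shift, or other enyne pathways). The fallback sets out from 20 and comes back at 21 with known chemistry. Hydroxycyclisation of the 1,6‑enyne with water as external nucleophile ((Ph3P)AuCl/AgSbF6 or PtCl2, wet dioxane) closes ring B and gives the ring‑fused vicinal diol F1, with the tertiary hydroxyl at C10 anti to the new C8–C9 bond. A classical acid‑mediated pinacol rearrangement of the diol F1 (BF3·OEt2 or TsOH, CH2Cl2) then ionises the tertiary hydroxyl and shifts C1, giving 21.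

Step 9 (metathesis onto a hindered 1,1‑disubstituted alkene and an sp3 Suzuki coupling). The fallback sets out from 14 and comes back at 19, replacing the tether by a carbonyl olefination. Ozonolysis of the methylene (O3, CH2Cl2–MeOH, −78 °C; Me2S) gives the α‑hydroxy ketone F2, which is silylated (Et3SiOTf, 2,6‑lutidine) to the α‑silyloxy ketone F3. Wittig reaction of the ketone F3 with the non‑stabilised ylide from (3‑carboxypropyl)triphenylphosphonium bromide (NaN(SiMe3)2, THF) gives the Z acid F4, because α‑alkoxy ketones give the Z‑trisubstituted allylic ether with the new chain cis to the oxygenated carbon. Nickel/photoredox decarboxylative coupling of the acid F4 with 16 (NiCl2·glyme, dtbbpy, Ir[dF(CF3)ppy]2(dtbbpy)PF6, Cs2CO3, blue light) gives the silyl ether F5. Removal of the O‑silyl group from F5 (PPTS, MeOH) gives 19.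

Step 6 (regioselectivity of the diazo homologation and tolerance of the β‑thio ketone). The fallback sets out from 9 and comes back at 11, replacing the diazo insertion by a cyclopropanation/fragmentation ring expansion. Kinetic enolisation on the unsubstituted side (LiN(iPr)2, Me3SiCl, THF, −78 °C) gives the silyl enol ether F6, and cyclopropanation (Et2Zn, CH2I2) gives the siloxycyclopropane F7. Oxidative ring opening of F7 with FeCl3 in DMF followed by NaOAc gives the cycloheptenone F8, and conjugate reduction of the enone F8 with K[HB(sBu)3] returns 11.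

**Further compounds**

F1 | step 11 | [4a,5‑dihydroxy‑9‑methyl‑3‑methylidene‑4‑[2‑(2‑oxo‑2,5‑dihydrofuran‑3‑yl)ethyl]decahydro‑1H‑benzo[7]annulen‑9‑yl]methyl acetate (ring‑B‑closed vicinal diol, stereochemistry as in SMILES) | C=C1CC[C@@H]2[C@](C)(COC(C)=O)CCCC(O)[C@]2(O)[C@@H]1CCC1=CCOC1=O
F2 | step 9 | {(1R,2R)‑4‑hydroxy‑1‑methyl‑3‑oxo‑2‑[4‑(triethylsilyl)but‑3‑yn‑1‑yl]cycloheptyl}methyl acetate | CC(=O)OC[C@]1(C)CCCC(O)C(=O)[C@@H]1CCC#C[Si](CC)(CC)CC
F3 | step 9 | {(1R,2R)‑1‑methyl‑3‑oxo‑4‑[(triethylsilyl)oxy]‑2‑[4‑(triethylsilyl)but‑3‑yn‑1‑yl]cycloheptyl}methyl acetate | CC(=O)OC[C@]1(C)CCCC(O[Si](CC)(CC)CC)C(=O)[C@@H]1CCC#C[Si](CC)(CC)CC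
F4 | step 9 | (4Z)‑4‑{(2R,3R)‑3‑(acetoxymethyl)‑3‑methyl‑7‑[(triethylsilyl)oxy]‑2‑[4‑(triethylsilyl)but‑3‑yn‑1‑yl]cycloheptylidene}butanoic acid | OC(=O)CC/C=C1\C(O[Si](CC)(CC)CC)CCC[C@@](C)(COC(C)=O)[C@H]1CCC#C[Si](CC)(CC)CC
F5 | step 9 | O‑triethylsilyl ether of 19 | CC[Si](CC)(CC)OC1CCC[C@@](C)(COC(C)=O)[C@@H](CCC#C[Si](CC)(CC)CC)/C1=C/CCC1=CCOC1=O
F6 | step 6 | {(1R,5S,6S)‑1‑methyl‑5‑[(phenylsulfanyl)methyl]‑6‑[4‑(triethylsilyl)but‑3‑yn‑1‑yl]‑4‑[(trimethylsilyl)oxy]cyclohex‑3‑en‑1‑yl}methyl acetate | CC(=O)OC[C@]1(C)CC=C(O[Si](C)(C)C)[C@@H](CSc2ccccc2)[C@@H]1CCC#C[Si](CC)(CC)CC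
F7 | step 6 | siloxycyclopropane (bicyclo[4.1.0]heptane) from cyclopropanation of the enol ether double bond of F6 | CC(=O)OC[C@]1(C)CC2CC2(O[Si](C)(C)C)[C@@H](CSc3ccccc3)[C@@H]1CCC#C[Si](CC)(CC)CC
F8 | step 6 | {(1R,6S,7S)‑1‑methyl‑5‑oxo‑6‑[(phenylsulfanyl)methyl]‑7‑[4‑(triethylsilyl)but‑3‑yn‑1‑yl]cyclohept‑3‑en‑1‑yl}methyl acetate | CC(=O)OC[C@]1(C)CC=CC(=O)[C@@H](CSc2ccccc2)[C@@H]1CCC#C[Si](CC)(CC)CC
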